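**Strategy.** Everything rests on cutting the bond between pyrone C6 and the quaternary cyclobutane carbon, and on reading the cyclobutane fused to the cyclohexene ring (the bicyclo[4.2.0]octadiene hidden under the peroxide bridge) as the 8π–6π valence isomer of a linear (E,Z,Z,E)-tetraene whose terminus is that quaternary carbon. A Pd-catalysed reductive syn-hydroarylation joins a pyronyl triflate to the methyl-capped alkyne of an open-chain (Z,Z,E)-trienyne. The tetraene formed folds in the same flask by conrotatory 8π and disrotatory 6π electrocyclization into the bicyclic diene, closing both carbocycles and setting four stereocentres. Resolution and a face-selective singlet-oxygen [4+2] complete the endoperoxide.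

Key step: step 9

Remark: no established method steers the 8π–6π cascade of an achiral tetraene to one enantiomer, so the cascade is run racemic and the absolute configuration is secured by resolution of the diene in step 10; which eluted enantiomer is (1R,6R,7S,8R) is to be assigned by ECD or VCD against calculation.

**Step 1**
Reactants: 1 dimethyl 3-oxopentanedioate
Product: 2 dimethyl 2,4-dimethyl-3-oxopentanedioate
Conditions: MeI (2.1 equiv), K2CO3, acetone, 23 °C
Reagents that add atoms: iodomethane, CI
Why: Double C-methylation of the doubly activated β-keto diester (enolate alkylation, one methyl per α-carbon); the two new stereocentres are of no consequence because both carbons become sp2 in step 2.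

**Step 2**
Reactants: 2 dimethyl 2,4-dimethyl-3-oxopentanedioate
Product: 3 4-hydroxy-6-methoxy-3,5-dimethyl-2H-pyran-2-one
Conditions: fuming H2SO4 (20% SO3), 0 → 23 °C; then ice
Reagents that add atoms: none
Why: Acid-mediated cyclocondensation (intramolecular O-acylation of the enolised β-keto ester by the second ester, with loss of methanol) should give the 6-alkoxy-4-hydroxy-2-pyranone; no stereocentre remains.

**Step 3**
Reactants: 3 4-hydroxy-6-methoxy-3,5-dimethyl-2H-pyran-2-one
Product: 4 6-methoxy-3,5-dimethyl-4-oxo-4H-pyran-2-yl trifluoromethanesulfonate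
Conditions: Tf2O, 2,6-di-tert-butyl-4-methylpyridine, CH2Cl2, −78 → 0 °C
Reagents that add atoms: trifluoromethanesulfonic anhydride, O=S(=O)(OS(=O)(=O)C(F)(F)F)C(F)(F)F
Why: O-Sulfonylation of the neutral vinylogous acid at the lactone carbonyl oxygen, the site at which hard electrophiles convert 4-hydroxy-2-pyranones into 2-alkoxy-4-pyranones and the only oxygen not flanked by two methyl groups, should give the enol triflate at the ring carbon next to the ring oxygen; the hindered base only scavenges acid.

**Step 4**
Reactants: 5 propyne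
Product: 7 2-[(Z)-2-bromoprop-1-en-1-yl]-4,4,5,5-tetramethyl-1,3,2-dioxaborolane, via (Z)-dibromo(2-bromoprop-1-enyl)borane 6 (not isolated)
Conditions: BBr3, CH2Cl2, −78 → 23 °C; then pinacol, 0 → 23 °C
Reagents that add atoms: boron tribromide, BrB(Br)Br; pinacol, CC(C)(O)C(C)(C)O
Why: syn-Bromoboration of the terminal alkyne places boron on the terminal and bromine on the internal carbon on the same side (Z), and esterification with pinacol gives the stable bromo-boronate.

**Step 5**
Reactants: 7 2-[(Z)-2-bromoprop-1-en-1-yl]-4,4,5,5-tetramethyl-1,3,2-dioxaborolane; 8 prop-1-yn-1-ylmagnesium bromide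
Product: 10 4,4,5,5-tetramethyl-2-[(Z)-2-methylpent-1-en-3-yn-1-yl]-1,3,2-dioxaborolane, via prop-1-ynylzinc bromide 9 (not isolated)
Conditions: 8, ZnBr2, THF, 0 °C; then 7, Pd(t-Bu3P)2 (1 mol %), 23 °C
Reagents that add atoms: none
Why: Negishi coupling of the alkynylzinc at the C–Br bond proceeds with retention of the alkene geometry while the pinacol boronate is a spectator under the base-free conditions.

**Step 6**
Reactants: 10 4,4,5,5-tetramethyl-2-[(Z)-2-methylpent-1-en-3-yn-1-yl]-1,3,2-dioxaborolane
Product: 11 (Z)-1-iodo-2-methylpent-1-en-3-yne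
Conditions: I2, aq. NaOH, THF, 0 → 23 °C
Reagents that add atoms: iodine, II
Why: Iododeboronation of the alkenylboronate through its hydroxide ate complex should replace boron by iodine with retention of the Z geometry.

**Step 7**
Reactants: 11 (Z)-1-iodo-2-methylpent-1-en-3-yne; 7 2-[(Z)-2-bromoprop-1-en-1-yl]-4,4,5,5-tetramethyl-1,3,2-dioxaborolane
Product: 14 2-[(1Z,3Z)-2,4-dimethylhepta-1,3-dien-5-yn-1-yl]-4,4,5,5-tetramethyl-1,3,2-dioxaborolane, via alkenyllithium 12 (not isolated), via alkenylzinc bromide 13 (not isolated)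
Conditions: n-BuLi, Et2O, −78 °C; ZnBr2, THF, −78 → 0 °C; then 7, Pd(t-Bu3P)2 (2 mol %), 23 °C
Reagents that add atoms: none
Why: Iodine–lithium exchange with retention, transmetalation to zinc and a second Negishi coupling at the C–Br bond of 7 (retention at both partners) add the next (Z)-C(Me)=CH unit and leave a new terminal boronate.

**Step 8**
Reactants: 14 2-[(1Z,3Z)-2,4-dimethylhepta-1,3-dien-5-yn-1-yl]-4,4,5,5-tetramethyl-1,3,2-dioxaborolane; 15 (E)-2-bromobut-2-ene
Product: 16 (2E,4Z,6Z)-3,5,7-trimethyldeca-2,4,6-trien-8-yne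
Conditions: Pd(PPh3)4 (5 mol %), aq. NaOH, THF, 45 °C, dark
Reagents that add atoms: none
Why: Suzuki–Miyaura coupling with retention at both alkenyl partners installs the (E)-but-2-en-2-yl end and completes the trienyne, which is not set up for an 8π closure as long as the fourth π unit is an alkyne.

**Step 9**
Reactants: 4 6-methoxy-3,5-dimethyl-4-oxo-4H-pyran-2-yl trifluoromethanesulfonate; 16 (2E,4Z,6Z)-3,5,7-trimethyldeca-2,4,6-trien-8-yne
Product: 19 rac-2-methoxy-3,5-dimethyl-6-[(1RS,6RS,7SR,8RS)-1,3,5,7,8-pentamethylbicyclo[4.2.0]octa-2,4-dien-7-yl]-4H-pyran-4-one, via (2E,4Z,6Z,8E)-tetraene 17 (not isolated), via rac-cyclooctatriene 18 (not isolated)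
Conditions: Pd(OAc)2 (5 mol %), PPh3 (10 mol %), HCO2K (3 equiv), DMF, 40 → 50 °C, dark; chromatography
Reagents that add atoms: none
Why: Pd(0) inserts into the C–OTf bond of 4, the pyronyl–Pd species adds syn across the alkyne of 16 with the pyrone going to the methyl-bearing carbon, and formate exchange, loss of CO2 and C–H reductive elimination release the (2E,4Z,6Z,8E)-tetraene 17, so the pyrone–carbon bond is made at the future quaternary cyclobutane carbon. The closest known reaction types are the formate-terminated reductive Heck reaction (syn-hydroarylation or hydrovinylation) of internal alkynes with aryl halides or enol triflates and the cross-coupling/8π–6π cascades of methyl-substituted (E,Z,Z,E)-tetraenes. 17 should not persist at 40–50 °C: thermal conrotatory 8π electrocyclization closes the eight-membered ring of 18, and thermal disrotatory 6π electrocyclization of its all-cis triene then forms the transannular bond that closes the cyclohexadiene and the cyclobutane at once. C7 and C8 are set relative to each other by conrotation and the alkene geometry (the pyrone and the terminal methyl, both "outside", end up trans, so 7-Me and 8-Me are cis), C1 and C6 are set cis to each other by disrotation, and no element controls the absolute sense, so 19 is racemic. The step needs the regiochemistry of insertion (secured by methyl versus branched dienyl on the alkyne and by palladium preferring the carbon conjugated to the triene), the E geometry of the new alkene (secured by syn addition) and hydride capture ahead of Heck-type insertion into the hindered trisubstituted alkenes of the chain (secured by excess formate). The sense of the 6π closure relative to C7/C8 (pyrone endo) is not dictated by orbital symmetry, so the endo isomer is expected together with the exo-pyrone diastereomer, which is removed by chromatography and can be re-equilibrated through 18 by mild heating.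

**Step 10**
Reactants: 19 rac-2-methoxy-3,5-dimethyl-6-[(1RS,6RS,7SR,8RS)-1,3,5,7,8-pentamethylbicyclo[4.2.0]octa-2,4-dien-7-yl]-4H-pyran-4-one
Product: 20 2-methoxy-3,5-dimethyl-6-[(1R,6R,7S,8R)-1,3,5,7,8-pentamethylbicyclo[4.2.0]octa-2,4-dien-7-yl]-4H-pyran-4-one
Conditions: preparative HPLC, amylose tris(3,5-dimethylphenylcarbamate) phase, n-hexane/i-PrOH, 20 °C
Reagents that add atoms: none
Why: Resolution of the racemate by chromatography on a chiral stationary phase (no bond is made or broken); the four stereocentres are configurationally stable at ambient temperature because racemization would require ring-opening back to achiral 17.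

**Step 11**
Reactants: 20 2-methoxy-3,5-dimethyl-6-[(1R,6R,7S,8R)-1,3,5,7,8-pentamethylbicyclo[4.2.0]octa-2,4-dien-7-yl]-4H-pyran-4-one
Product: 21 2-methoxy-3,5-dimethyl-6-[(1S,2R,3S,4R,5R,6R)-1,3,4,5,10-pentamethyl-7,8-dioxatricyclo[4.2.2.0(2,5)]dec-9-en-3-yl]-4H-pyran-4-one
Conditions: O2, methylene blue (cat.), CH2Cl2, visible light, −20 °C
Reagents that add atoms: dioxygen, O=O
Why: [4+2] Cycloaddition of singlet oxygen (dye-sensitized photooxygenation) to the s-cis-locked cyclohexadiene; oxygen should add to the convex face anti to the cyclobutane, whose endo pyrone shields the other face, which sets both C–O stereocentres syn to the angular methyl and the ring-fusion hydrogen.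

**Compound list**

1 | dimethyl 3-oxopentanedioate | COC(=O)CC(=O)CC(=O)OC | starting material
2 | dimethyl 2,4-dimethyl-3-oxopentanedioate (stereoisomer mixture, not controlled) | COC(=O)C(C)C(=O)C(C)C(=O)OC | intermediate
3 | 4-hydroxy-6-methoxy-3,5-dimethyl-2H-pyran-2-one | COc1oc(=O)c(C)c(O)c1C | intermediate
4 | 6-methoxy-3,5-dimethyl-4-oxo-4H-pyran-2-yl trifluoromethanesulfonate | COc1oc(OS(=O)(=O)C(F)(F)F)c(C)c(=O)c1C | intermediate
5 | propyne | CC#C | starting material
6 | (Z)-dibromo(2-bromoprop-1-en-1-yl)borane (formed in the flask, not isolated) | Br/C(C)=C\B(Br)Br | intermediate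
7 | 2-[(Z)-2-bromoprop-1-en-1-yl]-4,4,5,5-tetramethyl-1,3,2-dioxaborolane (Br and B cis) | Br/C(C)=C\B1OC(C)(C)C(C)(C)O1 | intermediate
8 | prop-1-yn-1-ylmagnesium bromide (THF solution) | CC#C[Mg]Br | starting material
9 | prop-1-yn-1-ylzinc bromide (formed in the flask, not isolated) | CC#C[Zn]Br | intermediate
10 | 4,4,5,5-tetramethyl-2-[(Z)-2-methylpent-1-en-3-yn-1-yl]-1,3,2-dioxaborolane (alkynyl and B cis) | CC#C/C(C)=C\B1OC(C)(C)C(C)(C)O1 | intermediate
11 | (Z)-1-iodo-2-methylpent-1-en-3-yne | CC#C/C(C)=C\I | intermediate
12 | [(Z)-2-methylpent-1-en-3-yn-1-yl]lithium (formed in the flask, not isolated) | CC#C/C(C)=C\[Li] | intermediate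
13 | bromo[(Z)-2-methylpent-1-en-3-yn-1-yl]zinc (formed in the flask, not isolated) | CC#C/C(C)=C\[Zn]Br | intermediate
14 | 2-[(1Z,3Z)-2,4-dimethylhepta-1,3-dien-5-yn-1-yl]-4,4,5,5-tetramethyl-1,3,2-dioxaborolane | CC#C/C(C)=C\C(C)=C/B1OC(C)(C)C(C)(C)O1 | intermediate
15 | (E)-2-bromobut-2-ene | C/C=C(C)/Br | starting material
16 | (2E,4Z,6Z)-3,5,7-trimethyldeca-2,4,6-trien-8-yne | C/C=C(C)/C=C(C)\C=C(C)/C#CC | intermediate
17 | 2-methoxy-3,5-dimethyl-6-[(2E,4Z,6Z,8E)-4,6,8-trimethyldeca-2,4,6,8-tetraen-2-yl]-4H-pyran-4-one (formed in the flask, not isolated) | COc1oc(/C(C)=C/C(C)=C\C(C)=C/C(C)=C/C)c(C)c(=O)c1C | intermediate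
18 | rac-2-methoxy-3,5-dimethyl-6-[(1RS,8RS,2Z,4Z,6Z)-1,3,5,7,8-pentamethylcycloocta-2,4,6-trien-1-yl]-4H-pyran-4-one (pyrone and 8-methyl trans; formed in the flask, not isolated) | COc1oc([C@]2(C)/C=C(C)\C=C(C)/C=C(C)\[C@H]2C)c(C)c(=O)c1C.COc1oc([C@@]2(C)/C=C(C)\C=C(C)/C=C(C)\[C@@H]2C)c(C)c(=O)c1C | intermediate
19 | rac-2-methoxy-3,5-dimethyl-6-[(1RS,6RS,7SR,8RS)-1,3,5,7,8-pentamethylbicyclo[4.2.0]octa-2,4-dien-7-yl]-4H-pyran-4-one (cis-fused; pyrone endo, i.e. on the side of the cyclohexadiene; 1-, 7- and 8-methyl exo) | COc1oc([C@@]2(C)[C@H](C)[C@@]3(C)C=C(C)C=C(C)[C@@H]23)c(C)c(=O)c1C.COc1oc([C@]2(C)[C@@H](C)[C@]3(C)C=C(C)C=C(C)[C@H]23)c(C)c(=O)c1C | intermediate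
20 | 2-methoxy-3,5-dimethyl-6-[(1R,6R,7S,8R)-1,3,5,7,8-pentamethylbicyclo[4.2.0]octa-2,4-dien-7-yl]-4H-pyran-4-one | COc1oc([C@@]2(C)[C@H](C)[C@@]3(C)C=C(C)C=C(C)[C@@H]23)c(C)c(=O)c1C | intermediate
21 | 2-methoxy-3,5-dimethyl-6-[(1S,2R,3S,4R,5R,6R)-1,3,4,5,10-pentamethyl-7,8-dioxatricyclo[4.2.2.0(2,5)]dec-9-en-3-yl]-4H-pyran-4-one (peroxide bridge anti to the cyclobutane; pyrone on the cyclobutane face turned towards the alkene bridge) | COc1oc([C@@]2(C)[C@H](C)[C@@]3(C)[C@@H]4OO[C@@](C)(C=C4C)[C@@H]23)c(C)c(=O)c1C | target

**Total step count:** 11. **Longest linear sequence:** 8 steps (steps 4 to 11).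

**Steps most likely to fail**

1. **Step 9.** What may go wrong:
   - insertion of the alkyne with the wrong regiochemistry;
   - hydride reduction of the pyronyl–palladium species before insertion;
   - Heck-type insertion of the alkenyl–palladium into the neighbouring triene before hydride capture;
   - an unfavourable endo/exo partition in the 6π closure.

   The fallback sets out from 16 and comes back at 19. The carbon–metal bond is made first and regioselectively by hydrozirconation (Cp2Zr(H)Cl, THF, 0 °C, short contact time), which should put zirconium on the less hindered, methyl-bearing alkyne carbon by syn addition and give chlorobis(cyclopentadienyl)[(2E,4Z,6Z,8E)-4,6,8-trimethyldeca-2,4,6,8-tetraen-2-yl]zirconium F1. Transmetalation with ZnCl2 gives chloro[(2E,4Z,6Z,8E)-4,6,8-trimethyldeca-2,4,6,8-tetraen-2-yl]zinc F2. This is coupled at 0 °C with triflate 4 under Pd(PPh3)4 (Negishi coupling) to give tetraene 17, which closes to 19 as in the main route. Because the metalated chain is itself a tetraene capable of 8π closure, it is made cold and used at once.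

2. **Step 3.** What may go wrong: sulfonylation at the C4 oxygen instead of the C2 carbonyl oxygen, or hydrolysis of the enol triflate during isolation. The fallback sets out from 3 and comes back at 19. O-Methylation with MeOTf gives the symmetrical 2,6-dimethoxy-3,5-dimethyl-4H-pyran-4-one F3, in which the two alkoxy-bearing ring carbons are equivalent. Conjugate addition–elimination of Bu3SnLi (THF, −78 °C) replaces one methoxy group and gives 2-methoxy-3,5-dimethyl-6-(tributylstannyl)-4H-pyran-4-one F4. Iododestannylation (I2, CH2Cl2, 0 °C) gives 6-iodo-2-methoxy-3,5-dimethyl-4H-pyran-4-one F5, which takes the place of 4 in step 9 under otherwise unchanged conditions.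

3. **Step 7.** What may go wrong: deprotonation of or addition to the enyne competing with halogen–lithium exchange, and loss or scrambling of the boronate during coupling with the bifunctional bromide. The fallback sets out from 10, omits step 6 and comes back at 16. It is an iterative Suzuki–Miyaura sequence with a masked boron. The dibromoborane 6 of step 4 is treated with N-methyliminodiacetic acid and 2,6-lutidine to give (Z)-2-bromoprop-1-en-1-ylboronic acid MIDA ester F6. Coupling of 10 with F6 (Pd(OAc)2/SPhos, K3PO4, THF, 45 °C, the sp3-boron of the MIDA ester staying inert) gives (1Z,3Z)-2,4-dimethylhepta-1,3-dien-5-yn-1-ylboronic acid MIDA ester F7. Slow-release coupling of F7 with 15 (Pd(OAc)2/SPhos, aq. K3PO4, dioxane, 60 °C) gives 16.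

**Further compounds**

F1 | step 9 | chlorobis(cyclopentadienyl)[(2E,4Z,6Z,8E)-4,6,8-trimethyldeca-2,4,6,8-tetraen-2-yl]zirconium | C/C=C(C)/C=C(C)\C=C(C)/C=C(\C)[Zr](Cl)(C1C=CC=C1)C1C=CC=C1
F2 | step 9 | chloro[(2E,4Z,6Z,8E)-4,6,8-trimethyldeca-2,4,6,8-tetraen-2-yl]zinc | C/C=C(C)/C=C(C)\C=C(C)/C=C(\C)[Zn]Cl
F3 | step 3 | 2,6-dimethoxy-3,5-dimethyl-4H-pyran-4-one | COc1oc(OC)c(C)c(=O)c1C
F4 | step 3 | 2-methoxy-3,5-dimethyl-6-(tributylstannyl)-4H-pyran-4-one | COc1oc([Sn](CCCC)(CCCC)CCCC)c(C)c(=O)c1C
F5 | step 3 | 6-iodo-2-methoxy-3,5-dimethyl-4H-pyran-4-one | COc1oc(I)c(C)c(=O)c1C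
F6 | step 7 | (Z)-2-bromoprop-1-en-1-ylboronic acid MIDA ester | C[N+]12CC(=O)O[B-]1(/C=C(/C)Br)OC(=O)C2
F7 | step 7 | (1Z,3Z)-2,4-dimethylhepta-1,3-dien-5-yn-1-ylboronic acid MIDA ester | CC#C/C(C)=C\C(C)=C/[B-]12OC(=O)C[N+]1(C)CC(=O)O2
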